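The numbers were set for the occasion; the flask was simulated.

Watch the catalyst.

| flask | starting material | precatalyst | time | remark |
|---|---|---|---|---|
| alpha | 0.20 M | 20 µM | 4.0 h | a closed flask charged with all of it at once and left for 4.0 h |
| epsilon | 0.20 M | 20 µM |  | a single well-mixed tank run continuously and read at steady state, 4.0 h in it on average |
| gamma | 0.20 M (fed, over 3.20 h) | 20 µM | 4.0 h | a stirred flask in which starting material is dosed at a steady rate over 3.20 h without added volume, worked up at 4.0 h |
| theta | 0.20 M | 20 µM | 4.0 h | plug flow through a tube for 4.0 h, no back-mixing |

    starting material + enzyme ⇌ complex (K1 = 6.8 M⁻¹, k1 = 2.6 × 10⁶ M⁻¹ h⁻¹)
    2 starting material → homo dimer (k2 = 7.8 × 10⁻⁴ M⁻¹ h⁻¹)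
    precatalyst → enzyme (k3 = 0.079 h⁻¹)
    starting material + complex → spent catalyst (k4 = 3.1 M⁻¹ h⁻¹)
    complex ⇌ enzyme + product (K5 = 0.14 M, k5 = 12000 h⁻¹)

- in percentages every species weighs as the starting material in it: one spent catalyst or homo dimer counts as two
- two of one species on the left: rate k times its square, two consumed each time
- the stated concentrations are those of everything mixed, before any reaction; amounts are the same in each set-up
- the feed brings no volume worth counting
- run time (alpha): 4.0 h

* the set-up with the highest amount of product at the outlet or at the end, in percent of the starting material put in ("none" if the first two lie within 2 percentage points) (alpha / epsilon / gamma / theta / none)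
* amount of product at the outlet or at the end, in percent of the starting material put in, alpha
* amount of product at the outlet or at the end, in percent of the starting material put in, epsilon
* amount of product at the outlet or at the end, in percent of the starting material put in, gamma
* amount of product at the outlet or at the end, in percent of the starting material put in, theta

Two views dispute these flasks, and mine is a budget. Complex either turns over to product or is killed by starting material. If I divide the forward rate of the turnover step by the rate of the death step, c(complex) and time both cancel, which leaves the turnover constant over the death constant times c(starting material). This is a turnover number, the forward turnovers per catalyst lost, N = 19400 at the charged c(starting material).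

By 4.0 h the precatalyst has released 27.1% of its charge in alpha. If every released catalyst spent its N turnovers, that would pay for 52.4% of the starting material, a ceiling rather than a yield. Complex has a half-life of 1.1 h against the death step at the charged c(starting material), shorter than the run, so I count catalyst loss within the run, though that figure holds for complex alone at that concentration.

On this budget view, dosing looks worth a bet. In gamma, with half the charge in the flask at mid-feed, N stands at twice its value, 38700. I therefore bet on gamma, ahead of alpha by more than 2 percentage points. My reckoning gives a ceiling and a ranking, not a yield for each set-up.

The forecast holds the other view, that slow release and the reversible conversion set the pace. It gives 21.3% for alpha, 21% for epsilon, 21.7% for gamma and 21.3% for theta, with best: none. On my favourite it says “dosing spares the catalyst but lowers early rate”.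

The simulation gives 21.5% for alpha, 21.0% for epsilon, 21.3% for gamma and 21.5% for theta, with best: none. The forecast stands and my bet is lost.

At 4.00 h, alpha has 11.5% of its catalyst charged as spent catalyst, out of the 27.1% released, and N times that amount is 22.2% of the charge, beside the 21.5% read. The budget view comes into its own in the neighbouring flask, alpha with 0.80 M of starting material. There N falls to 4840, and the same released catalyst pays for 3.28% of that charge, far under the 48.8% that the two equilibrium constants allow. That flask read 2.92% product, with 24.1% of its catalyst charged as spent catalyst and 72.9% still precatalyst.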